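At 5.00 d, the elm run stands at 81 % isomer of the product A and the cedar run at 80 %, a gap of 1 percentage point against a scatter of 2 points, although c(substrate) was 0.13 M in elm and 0.30 M in cedar.

in all of them: catalyst 0.20 mM

|  | substrate | reagent | remark | time |
|---|---|---|---|---|
| elm | 0.13 M | 0.50 M | run made earlier |  |
| cedar | 0.30 M | 0.50 M | run made earlier |  |
| flask | 0.20 M | 0.500 M |  | 8.0 d |

| run | time / d | isomer of the product A / % | target / % |
|---|---|---|---|
| elm | 0.833 | 30 | 34 |
| elm | 1.67 | 51 | 28 |
| elm | 2.50 | 62 | 23 |
| elm | 3.00 | 69 | 13 |
| elm | 4.00 | 74 | 14 |
| elm | 5.00 | 81 | 5 |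
| cedar | 0.333 | 17 | 35 |
| cedar | 0.833 | 29 | 34 |
| cedar | 1.67 | 43 | 28 |
| cedar | 2.50 | 54 | 20 |
| cedar | 4.00 | 75 | 13 |
| cedar | 5.00 | 80 | 11 |

(each reading ± 2 percentage points)

- the numbers in the tables scatter with a standard deviation of 2 points

1. ratio of isomer of the product A to target at 3.0 min
2. ratio of isomer of the product A to target at 3.0 h
3. ratio of isomer of the product A to target at 8.0 d
4. which of isomer of the product A and target there is more of at 8.0 d

Reagent and catalyst were charged alike in elm and cedar, and I read the two runs as ending together in percent despite their different substrate charges. I expect the flask, whose c(substrate) lies between theirs, to follow them.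

What I watch is the leftover, meaning the charge that is not yet isomer of the product A. I replace the scattered curve by its mean: summing target and leftover over the readings of each run and dividing gives 0.502 for elm and 0.467 for cedar. Their mean, 0.485, is the target share: target divided by leftover. The mean passes over elm's last single share, 0.263, which comes from a leftover of 19.0 %, where a reading's scatter weighs heavily. I read this share as a pool in quick exchange (a pre-equilibrium) that slowly drains.

Between 0.833 d and 5.00 d the leftover of elm and cedar, taken together, decays with a rate constant of 0.308 d⁻¹. At that pace I reckon the leftover at 7.73 % at 8.0 d, and my estimate of the ratio is 24.6. The share says nothing about 3.0 min or 3.0 h, which lie before the first reading.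

The forecast gives 0.33, 0.38 and 20 (from 9 to 45), with isomer of the product A ahead, holding that “the pool drains irreversibly to the isomer”. Its last ratio is lower than mine.

The flask gives 0.151 at 3.0 min, 0.279 at 3.0 h and 19.2 at 8.0 d, with isomer of the product A ahead.

    substrate + reagent ⇌ target (K = 6.00 L mol⁻¹, k = 0.920 L mol⁻¹ h⁻¹)
    substrate + reagent ⇌ isomer of the product A (K = 250 L mol⁻¹, k = 0.130 L mol⁻¹ h⁻¹)
    target ⇌ isomer of the product B (K = 0.530, k = 2.50 h⁻¹)
    target + catalyst ⇌ isomer of the product A + catalyst, rate k4*[catalyst]*[target] forward; the back reaction follows from the equilibrium constant (k = 45.0 L mol⁻¹ h⁻¹)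

The flask holds 90.4 % isomer of the product A and 4.70 % target, so its leftover is 9.65 % and its target share is 0.487. Target's half-life for going back to substrate and reagent, 0.19 d, is short against 8.0 d. The neighbour flask with c(catalyst) = 1.2 × 10⁻⁴ M holds 88.2 % isomer of the product A at 8.00 d, so the share 0.485 gives it a ratio of 15.4, and that flask shows 15.3.

The numbers in the tables were generated by integration for an exercise; noise was put on by code.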